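**Assumption:** the target has no stereocentre, stereogenic axis or stereogenic double bond, so there is no enantiomer to select. It is delivered as the free tris(hydrogen sulfate) as drawn, by cold acidification of its potassium salt; for storage the salt is preferable.

## Retrosynthetic overview
1. Endgame without protecting groups or SO3·amine: all three ArOSO3H groups are unmasked in one operation from two O–SO2F groups (O-3, O-7) and a 3',4'-catechol cyclic sulfate. The cyclic sulfate opens with loss of the better leaving 4'-phenoxide, which fixes 3'-OSO3H and 4'-OH.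
2. That S(VI) triad comes from quercetin and SO2F2 alone. One reagent sorts the five OH groups: catechol to a ring, 3-OH and 7-OH to OSO2F, chelated 5-OH untouched.
3. Quercetin comes from its 3,3',4'-trimethyl ether, made from phloroglucinol and an α-methoxy-β-keto ester by uncatalysed thermal Mentzer annulation (C4–C4a and O1–C2). This replaces the chalcone/AFO and Baker–Venkataraman routes.
4. The β-keto ester comes from methyl methoxyacetate and 3,4-dimethoxybenzoyl chloride by crossed Claisen acylation.
5. Ring order: A and B are bought, pyranone C is formed in step 2, and a temporary dioxathiole ring is closed in step 4 and opened in step 5.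

## Route

**Step 1**
Reactants: 1 methyl methoxyacetate; 2 3,4-dimethoxybenzoyl chloride
Product: 4 methyl 3-(3,4-dimethoxyphenyl)-2-methoxy-3-oxopropanoate (racemic), via chelated lithium enolate 3 (not isolated)
Conditions: 1 (2.1 equiv), LiHMDS (2.1 equiv), THF, −78 °C, 45 min; then 2 (1.0 equiv), −78 → −20 °C; aq. NH4Cl
Reagents that add atoms: none
Why: Crossed Claisen C-acylation of a lithium ester enolate, in which the non-enolisable aroyl chloride can only be the acceptor and the second equivalent of enolate deprotonates the more acidic β-keto ester so it is not acylated twice; the new α-carbon is racemic, configurationally labile and becomes sp2 in step 2.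

**Step 2**
Reactants: 4 methyl 3-(3,4-dimethoxyphenyl)-2-methoxy-3-oxopropanoate (1.5 equiv); 5 phloroglucinol (anhydrous)
Product: 8 5,7-dihydroxy-3,3',4'-trimethoxyflavone, via α-oxoketene 6 (not isolated), via 2-methoxy-1,3-diketone 7 (not isolated)
Conditions: neat melt (or Ph2O), 240 °C, microwave 10–15 min or oil bath 2 h, N2 sweep to remove MeOH and H2O
Reagents that add atoms: none
Why: Mentzer pyrone synthesis (uncatalysed thermal phenol/β-keto ester condensation), in which 4 loses MeOH to α-oxoketene 6, this acylates the symmetric and strongly C-nucleophilic phloroglucinol (directly or by O-acylation and thermal Fries shift) to 7, and an ortho-OH of 7 adds to the aroyl ketone and dehydrates to the flavone rather than the Pechmann coumarin because no acid is present; no stereocentre remains.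

**Step 3**
Reactants: 8 5,7-dihydroxy-3,3',4'-trimethoxyflavone
Product: 9 quercetin (3,3',4',5,7-pentahydroxyflavone)
Conditions: BBr3 (8 equiv), CH2Cl2, −78 °C → rt, 16 h; then ice-water
Reagents that add atoms: none
Why: Lewis-acid methyl ether cleavage (BBr3 demethylation) removes the two aryl OMe groups and the carbonyl-chelated 3-OMe by bromide SN2 on the boron-activated methyl groups, and the chromone core is inert to it.

**Step 4**
Reactants: 9 quercetin
Product: 11 quercetin 3',4'-cyclic sulfate 3,7-bis(fluorosulfate), via quercetin 3,7,4'-tris(fluorosulfate) 10 (not isolated)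
Conditions: SO2F2 (balloon, or generated ex situ in a two-chamber reactor), Et3N (4.05 equiv, added slowly last), degassed MeCN, 0 °C → rt, 3 h; cold 0.5 M HCl wash, short SiO2 plug
Reagents that add atoms: sulfuryl fluoride, O=S(=O)(F)F
Why: SuFEx fluorosulfation with base as the limiting reagent, in which only the four non-chelated hydroxyls are deprotonated and captured by SO2F2, the 3'-phenoxide next to the 4'-OSO2F group of 10 closes on sulfur with loss of fluoride (the known fate of catechols with SO2F2), the 5-OH stays locked in its hydrogen bond to C4=O as in selective 7-O-triflation of 5-hydroxyflavones, and Et3N alone does not promote ArOSO2F/ArOH cross-coupling.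

**Step 5**
Reactants: 11 quercetin 3',4'-cyclic sulfate 3,7-bis(fluorosulfate)
Product: 13 quercetin 3,3',7-tris(hydrogen sulfate), via tris(benzamido sulfate) adduct 12 (not isolated)
Conditions: PhC(O)NHOH (6 equiv), K2CO3 (8 equiv), MeCN/H2O 1:1, Ar, 0 °C → rt, 2 h (11 in MeCN added to the pre-formed hydroxamate); then 1 M HCl, 0 °C, pH ≈ 1; Sephadex LH-20, lyophilise
Reagents that add atoms: benzohydroxamic acid (N-hydroxybenzamide), O=C(NO)c1ccccc1
Why: Proposed new method: the α-effect nucleophile benzohydroxamate attacks each S(VI) centre, displacing fluoride at O-3 and O-7 and, at the strained catechol cyclic sulfate, the better nucleofuge, namely the 4'-phenoxide that is para-conjugated to the C4 carbonyl (4'-OH pKa about 8.5 against at least 10 for 3'-OH), so sulfur stays on O-3'; each ArO–SO2–O–NH–C(O)Ph unit of 12 is then N-deprotonated and undergoes Lossen rearrangement with ArOSO3− as leaving group, which delivers the three sulfate monoesters irreversibly while PhNCO is hydrolysed to aniline and CO2, and any reversible re-closure of the 3'-adduct funnels the same way because the 4'-phenoxide isomer is also the thermodynamically favoured one; the closest known reaction types are hydroxamic-acid (Lossen) unmasking of aryl fluorosulfates to aryl sulfates and alkaline opening of 4-nitrocatechol cyclic sulfate to 2-hydroxy-5-nitrophenyl sulfate; no stereocentre is involved.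

## Compound list
1 | methyl methoxyacetate | COCC(=O)OC | starting material
2 | 3,4-dimethoxybenzoyl chloride | COc1ccc(C(=O)Cl)cc1OC | starting material
3 | chelated lithium enolate of 1 (α-OMe cis to OLi; geometry has no consequence) | CO/C=C(\O[Li])OC | intermediate (not isolated)
4 | methyl 3-(3,4-dimethoxyphenyl)-2-methoxy-3-oxopropanoate (racemic, labile α-centre) | COC(=O)C(OC)C(=O)c1ccc(OC)c(OC)c1 | intermediate
5 | phloroglucinol (benzene-1,3,5-triol) | Oc1cc(O)cc(O)c1 | starting material
6 | α-oxoketene, 2-(3,4-dimethoxybenzoyl)-2-methoxyethenone | COC(=C=O)C(=O)c1ccc(OC)c(OC)c1 | intermediate (not isolated)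
7 | 1-(3,4-dimethoxyphenyl)-2-methoxy-3-(2,4,6-trihydroxyphenyl)propane-1,3-dione (racemic) | COC(C(=O)c1ccc(OC)c(OC)c1)C(=O)c1c(O)cc(O)cc1O | intermediate (not isolated)
8 | 5,7-dihydroxy-3,3',4'-trimethoxyflavone | COc1ccc(-c2oc3cc(O)cc(O)c3c(=O)c2OC)cc1OC | intermediate
9 | quercetin | O=c1c(O)c(-c2ccc(O)c(O)c2)oc2cc(O)cc(O)c12 | intermediate
10 | quercetin 3,7,4'-tris(fluorosulfate) (3'-OH and 5-OH free) | O=c1c(OS(=O)(=O)F)c(-c2ccc(OS(=O)(=O)F)c(O)c2)oc2cc(OS(=O)(=O)F)cc(O)c12 | intermediate (not isolated)
11 | 2-(2,2-dioxo-1,3,2-benzodioxathiol-5-yl)-5-hydroxy-4-oxo-4H-chromene-3,7-diyl bis(fluorosulfate) | O=c1c(OS(=O)(=O)F)c(-c2ccc3OS(=O)(=O)Oc3c2)oc2cc(OS(=O)(=O)F)cc(O)c12 | intermediate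
12 | quercetin carrying SO2–O–NH–C(O)Ph on O-3, O-7 and O-3' (4'-OH and 5-OH free; drawn with all three sites at the adduct stage) | O=c1c(OS(=O)(=O)ONC(=O)c3ccccc3)c(-c2ccc(O)c(OS(=O)(=O)ONC(=O)c3ccccc3)c2)oc2cc(OS(=O)(=O)ONC(=O)c3ccccc3)cc(O)c12 | intermediate (not isolated)
13 | quercetin 3,3',7-tris(hydrogen sulfate) | O=c1c(OS(=O)(=O)O)c(-c2ccc(O)c(OS(=O)(=O)O)c2)oc2cc(OS(=O)(=O)O)cc(O)c12 | target

## Totals
Total step count: 5. Longest linear sequence: 5 (1 or 2 → 4 → 8 → 9 → 11 → 13).

## Three steps most likely to fail

**Step 5 (most risky).** Three failure modes are foreseeable. ArO–S cleavage instead of S–F cleavage at O-3 or O-7 would lose a sulfate. An imperfect 3'/4' ratio could not be separated at the polyanion stage. The 4'-phenoxide could be carbamoylated by PhNCO.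

The fallback sets out from 11 and comes back at 13. It replaces direct O-atom transfer by an isolable protected sulfate. Compound 11 is treated with 2,2,2-trichloroethanol and Cs2CO3 in MeCN at 0 °C. Trichloroethoxide exchanges both S–F bonds and opens the cyclic sulfate, giving the neutral, silica-stable quercetin 3,7,3'-tris(2,2,2-trichloroethyl sulfate) F1. Any 4'-regioisomer or partly cleaved material is removed from it by chromatography. Reductive fragmentation of the three trichloroethyl groups with Zn dust and ammonium formate in MeOH at rt, followed by the same cold acidification, gives 13.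

**Step 4.** Possible failures are 5-O-fluorosulfation, diaryl sulfate oligomers, or oxidation of the quercetin polyanion.

The fallback sets out from 9 and comes back at 11. It addresses the hydroxyl classes one at a time.
- Compound 9 is heated with dichlorodiphenylmethane in Ph2O at 175 °C, which masks only the catechol and gives 3',4'-O-diphenylmethylenequercetin F2.
- The two remaining non-chelated hydroxyls are fluorosulfated with the weighable solid reagent AISF (2.1 equiv) and DBU in THF, giving 3',4'-O-diphenylmethylenequercetin 3,7-bis(fluorosulfate) F3.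
- The ketal is cleaved in AcOH/H2O 4:1 at reflux, which S–F bonds tolerate, giving quercetin 3,7-bis(fluorosulfate) F4.
- The only reactive site left, the free catechol, is closed with SO2F2 and Et3N (2.0 equiv) in MeCN through 10 to give 11.

**Step 2.** Possible failures are hydrolysis and decarboxylation of the keto ester by the water formed in the ring closure, Pechmann coumarin formation, or tar at 240 °C.

The fallback sets out from 5 and comes back at 8. It builds the C3 unit on ring A first.
- Houben–Hoesch acylation of 5 with methoxyacetonitrile (ZnCl2, HCl gas, Et2O, 0 °C) gives 2-methoxy-1-(2,4,6-trihydroxyphenyl)ethanimine F5, which precipitates as its hydrochloride.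
- Hydrolysis in boiling water gives 2-methoxy-1-(2,4,6-trihydroxyphenyl)ethanone F6.
- Allan–Robinson condensation with commercial 3,4-dimethoxybenzoic anhydride and sodium 3,4-dimethoxybenzoate at 180 °C gives 5-hydroxy-3,3',4'-trimethoxyflavon-7-yl 3,4-dimethoxybenzoate F7.
- Saponification of that ester with KOH in aqueous EtOH, then acidification, gives 8.

## Further compounds
F1 | step 5 | quercetin 3,7,3'-tris(2,2,2-trichloroethyl sulfate) | O=c1c(OS(=O)(=O)OCC(Cl)(Cl)Cl)c(-c2ccc(O)c(OS(=O)(=O)OCC(Cl)(Cl)Cl)c2)oc2cc(OS(=O)(=O)OCC(Cl)(Cl)Cl)cc(O)c12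
F2 | step 4 | 3',4'-O-diphenylmethylenequercetin | O=c1c(O)c(-c2ccc3OC(c4ccccc4)(c4ccccc4)Oc3c2)oc2cc(O)cc(O)c12
F3 | step 4 | 3',4'-O-diphenylmethylenequercetin 3,7-bis(fluorosulfate) | O=c1c(OS(=O)(=O)F)c(-c2ccc3OC(c4ccccc4)(c4ccccc4)Oc3c2)oc2cc(OS(=O)(=O)F)cc(O)c12
F4 | step 4 | quercetin 3,7-bis(fluorosulfate) | O=c1c(OS(=O)(=O)F)c(-c2ccc(O)c(O)c2)oc2cc(OS(=O)(=O)F)cc(O)c12
F5 | step 2 | 2-methoxy-1-(2,4,6-trihydroxyphenyl)ethanimine | COCC(=N)c1c(O)cc(O)cc1O
F6 | step 2 | 2-methoxy-1-(2,4,6-trihydroxyphenyl)ethanone | COCC(=O)c1c(O)cc(O)cc1O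
F7 | step 2 | 5-hydroxy-3,3',4'-trimethoxyflavon-7-yl 3,4-dimethoxybenzoate | COc1ccc(cc1OC)C(=O)Oc1cc(O)c2c(=O)c(OC)c(-c3ccc(OC)c(OC)c3)oc2c1
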